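**Assumptions (one line each).** (i) The target's relative configuration is taken as drawn: trans-fused hydroazulene, OH on C-a cis to the angular Me, epoxide O on the face anti to the angular Me. (ii) The Buchner product is racemic. Its only stereocentre is destroyed in Step 3, and absolute configuration is set at the quaternary carbon in Step 4.

Labels used below: a = C(OH)iPr, b and c = ring CH2's, d = quaternary CMe, e = CH2 next to d, f/g = epoxide CH/C(Me), h = CH2, i = CH–OAr, j = ring-fusion CH.

## Retrosynthesis
- The target comes from epoxidation of the p-hydroxybenzoate 15.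
- The i-ester is made by Mitsunobu esterification of diol 12, which inverts C-i.
- Diol 12 comes from iPr addition to a hydroazulenone ketone, then directed epoxidation of the i=h alkene of the resulting diene and hydride opening of the epoxide.
- The angular methyl comes from Cu-catalysed asymmetric conjugate addition to a fused cyclopentenone.
- That enone is an isomer of the Buchner product. The intramolecular Buchner reaction of the p-tolyl diazoketone dearomatises the arene and forms the 7-ring and the fused 5-ring in one step. The arene methyl ends up on C-g of the f=g alkene.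

## Forward route

**Step 1**
Reactants: 1 (3-(4-methylphenyl)propanoic acid); 2 (diazomethane)
Product: 3 (1-diazo-4-(p-tolyl)butan-2-one)
Conditions: (COCl)2, cat. DMF, CH2Cl2; then CH2N2, Et2O, 0 °C
Reagents that add atoms: diazomethane, C=[N+]=[N-] (supplies the CHN2 carbon). Oxalyl chloride leaves no atoms.
Why: Arndt–Eistert-type acylation of diazomethane via the acid chloride gives the α-diazoketone.

**Step 2 (key step)**
Reactants: 3
Product: 4 (racemic 2,3-dihydroazulen-1(8aH)-one bearing a 6-methyl cycloheptatriene, the Buchner product)
Conditions: Rh2(OAc)4 (1 mol%), CH2Cl2, 40 °C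
Reagents that add atoms: none
Why: The Rh carbenoid adds across the ipso/ortho bond of the p-tolyl ring (dearomative intramolecular Buchner reaction), and the norcaradiene opens to the cycloheptatriene. This fuses the 5-ring and 7-ring in one step and leaves the arene methyl on the f=g alkene.

**Step 3**
Reactants: 4
Product: 5 (cross-conjugated azulenone tautomer with j=d double bond, CH2 at e)
Conditions: DBU (10 mol%), PhMe, 25 °C
Reagents that add atoms: none
Why: Proposed new method: deprotonation at the acidic bis-allylic α-CH (j) gives a trienolate, and γ-protonation at e gives the fused tetrasubstituted cyclopentenone, which has an electrophilic β-carbon at d; the closest known reaction is base-induced tautomerisation of Buchner azulenones. This step also removes the labile j stereocentre, so Step 4 sets the absolute configuration.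

**Step 4**
Reactants: 5; 6 (MeMgBr)
Product: 7 (ketone with angular Me at d, β,γ-diene i=h–g=f)
Conditions: MeMgBr, CuBr·SMe2 (5 mol%), chiral ferrocenyl diphosphine (Josiphos-type, 6 mol%), MTBE, –78 °C; then NH4Cl(aq)
Reagents that add atoms: methylmagnesium bromide, C[Mg]Br
Why: Proposed new method: Cu-catalysed asymmetric 1,4-addition of Me to the β,β-disubstituted enone creates the quaternary C-d; the closest known reaction is Feringa-type Cu/Josiphos Grignard conjugate addition to β-substituted cyclic enones. Kinetic α-protonation of the trienolate at j, anti to the new angular Me, should give the trans ring fusion.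

**Step 5**
Reactants: 7; 8 (iPrMgCl)
Product: 9 (tertiary alcohol, a-OH)
Conditions: iPrMgCl·LiCl, CeCl3, THF, –78 °C
Reagents that add atoms: isopropylmagnesium chloride, CC(C)[Mg]Cl
Why: Organocerium 1,2-addition avoids enolisation at the acidic j–H, and iPr attacks the face opposite the angular Me, which places OH cis to Me as in the target.

**Step 6**
Reactants: 9; 10 (TBHP)
Product: 11 (i,h-epoxy alcohol; f=g retained)
Conditions: VO(acac)2 (5 mol%), TBHP, CH2Cl2, 0 °C
Reagents that add atoms: tert-butyl hydroperoxide, CC(C)(C)OO (supplies the epoxide O)
Why: The V(V) hydroxy-directed epoxidation (Sharpless–Michaelson type) selects the homoallylic i=h alkene over the remote f=g alkene and delivers O syn to the a-OH. That is the face opposite the target C-i configuration, which Step 8 corrects.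

**Step 7**
Reactants: 11
Product: 12 (diol)
Conditions: LiEt3BH, THF, 0 °C to rt
Reagents that add atoms: none
Why: Proposed new method: hydride attacks the less hindered, allylic epoxide carbon h (SN2), leaving O on i and the f=g alkene intact; the closest known reaction is Super-Hydride opening of vinyl epoxides. A non-chelating hydride is used to avoid proximal delivery from the a-alkoxide.

**Step 8**
Reactants: 12; 13 (4-acetoxybenzoic acid)
Product: 14 (i-ester with inverted C-i; a-OH free)
Conditions: PPh3, DIAD, THF, 0 °C to rt
Reagents that add atoms: 4-acetoxybenzoic acid, CC(=O)Oc1ccc(cc1)C(=O)O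
Why: Mitsunobu esterification inverts the secondary C-i centre (SN2) to the target configuration, and the hindered tertiary alcohol does not react.

**Step 9**
Reactants: 14
Product: 15 (p-hydroxybenzoate ester)
Conditions: H2NNH2·AcOH, DMF, rt
Reagents that add atoms: none
Why: Hydrazinolysis cleaves the aryl acetate selectively and leaves the hindered secondary benzoate, tertiary alcohol and alkene untouched.

**Step 10**
Reactants: 15; 16 (mCPBA)
Product: 17 (target)
Conditions: mCPBA, NaHCO3, CH2Cl2, 0 °C
Reagents that add atoms: meta-chloroperbenzoic acid, OOC(=O)c1cccc(Cl)c1 (supplies the epoxide O)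
Why: Electrophilic Prilezhaev epoxidation of the trisubstituted f=g alkene occurs from the face anti to the angular Me, giving a cis epoxide on the same face as the C-i ester; the phenol, benzoate and tertiary OH are unaffected.

## Compound list
| No. | Name | SMILES | Role |
|---|---|---|---|
| 1 | 3-(4-methylphenyl)propanoic acid | Cc1ccc(CCC(=O)O)cc1 | starting material |
| 2 | diazomethane | C=[N+]=[N-] | reagent |
| 3 | 1-diazo-4-(p-tolyl)butan-2-one | Cc1ccc(CCC(=O)C=[N+]=[N-])cc1 | intermediate |
| 4 | Buchner azulenone (racemic) | O=C1CCC2=CC=C(C)C=CC12 | intermediate |
| 5 | conjugated azulenone tautomer | O=C1CCC2=C1C=CC(C)=CC2 | intermediate |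
| 6 | methylmagnesium bromide | C[Mg]Br | reagent |
| 7 | angular-methyl ketone | O=C1CC[C@]2(C)CC=C(C)C=C[C@@H]12 | intermediate |
| 8 | isopropylmagnesium chloride | CC(C)[Mg]Cl | reagent |
| 9 | tertiary alcohol (diene) | CC(C)[C@]1(O)CC[C@]2(C)CC=C(C)C=C[C@H]21 | intermediate |
| 10 | tert-butyl hydroperoxide | CC(C)(C)OO | reagent |
| 11 | i,h-epoxy alcohol | CC(C)[C@]1(O)CC[C@]2(C)CC=C(C)[C@H]3O[C@H]3[C@H]21 | intermediate |
| 12 | diol | CC(C)[C@]1(O)CC[C@]2(C)CC=C(C)C[C@@H](O)[C@H]21 | intermediate |
| 13 | 4-acetoxybenzoic acid | CC(=O)Oc1ccc(cc1)C(=O)O | reagent |
| 14 | 4-acetoxybenzoate ester | CC(C)[C@]1(O)CC[C@]2(C)CC=C(C)C[C@H](OC(=O)c3ccc(OC(C)=O)cc3)[C@H]21 | intermediate |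
| 15 | p-hydroxybenzoate ester | CC(C)[C@]1(O)CC[C@]2(C)CC=C(C)C[C@H](OC(=O)c3ccc(O)cc3)[C@H]21 | intermediate |
| 16 | mCPBA | OOC(=O)c1cccc(Cl)c1 | reagent |
| 17 | target | CC(C)[C@]1(O)CC[C@]2(C)C[C@@H]3O[C@]3(C)C[C@H](OC(=O)c3ccc(O)cc3)[C@H]21 | target |

**Total steps: 10. Longest linear sequence: 10 (from 1).**

## Three steps most likely to fail
1. **Step 4 (asymmetric Me addition, ee, and trans-fusion).** Fallback that changes the approach: add Me2CuLi/TMSCl racemically, then resolve at diol 12 as diastereomeric camphanates. Alternatively, use the α-methyl diazoketone (from 1 and diazoethane) so the quaternary Me forms in the Buchner step itself.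
2. **Step 3 (selective isomerisation to enone 5).** The tautomer with sp3 at f or h may be more stable and would be inert to the cuprate. Fallback: use the α-methyl diazoketone Buchner variant above, with a different oxidation-state plan for the ring carbonyl, instead of an enone-conjugate-addition route.
3. **Steps 6–7 (regio- and stereo-controlled installation of O at C-i).** The vanadium epoxidation or the hydride opening may choose the wrong alkene, carbon or face. Fallback: use 3-(4-methoxyphenyl)propanoic acid as the Buchner precursor. Enol-ether hydrolysis then gives a g-ketone enone with i as the β-carbon, and Weitz–Scheffer epoxidation followed by SmI2 reduction installs i–OH. The f=g(Me) alkene is rebuilt from the ketone by enol triflate formation and methylation.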